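The X left over when L stopped rising is where I started: the grey run kept 0.130 M of it per starting volume, and the green run 0.00250 M.

| flask | X | D | remark | time |
|---|---|---|---|---|
| green | 0.25 M | 0.25 M (fed, over 15 s) | run made earlier; the fed solution adds 0.50 times the starting volume |  |
| grey | 0.38 M | 0.25 M (fed, over 15 s) | run made earlier; the fed solution adds 0.50 times the starting volume |  |
| flask | 0.50 M | 0.250 M (fed, over 15 s) | the fed solution adds 0.50 times the starting volume | 8.0 min |

| green: time / min | green: L / % | grey: time / min | grey: L / % |
|---|---|---|---|
| 1.00 | 98.9 | 1.00 | 65.7 |
| 2.00 | 98.9 | 2.00 | 65.6 |
| 3.00 | 99.0 | 3.00 | 65.8 |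
| 4.00 | 98.9 | 4.00 | 65.6 |
| 5.00 | 99.3 | 5.00 | 66.0 |

(each reading ± 0.3 percentage points)

1. at 8.0 min, what has stopped the reaction, if anything has (all of X has reacted / D has run out first / it is still moving)
2. how much L there is at 8.0 min, in percent of the X charged

- charges are per starting volume, the dose included; the dosed solution carries all of it
- the numbers in the tables scatter with a standard deviation of 0.3 percentage points
- reactions considered so far: X + D -> L; D -> G
- the reaction counts as stopped when no species that holds the X changes by six tenths of a point or more over the second half of the time

Both runs were flat by their first reading, so I compared shares instead of times. D can go to L or to G, and dividing the rate into L by the sum of both rates removes time. From the mean readings, the grey run gives 99.9% for the capture f, the part of the charged D found as L. The green run gives 99.0%.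

These two ways part by 0.90 percentage points, more than the scatter of one reading. I distrusted the green value because its leftover X was far smaller than the grey run's, so late D there met a thinned X. My flask should keep 0.250 M of X, more than the grey run, so I carried the grey f, with c for a charge per starting volume:

L, in percent of X charged = min(f × c(D) / c(X), 100%)

For the flask this gave me 50.0%, with D as the limiting reagent.

The forecast said "D has run out first" and 49.9%, because “D should be captured even more efficiently”. My figure lies within the scatter of one reading of the forecast's.

    X + D → L, rate k1*[X]*[D]^0.5 (k = 4.00 M⁻⁰·⁵ s⁻¹)
    D → G (k = 0.0230 s⁻¹)

The flask gave "D has run out first" and L 50.0%, a capture of >99.9%. At 8.00 min, 50% of the X and 0% of the D remained, and L had stood at 49.9% already at 0.250 min, when the feed ended. A neighbour flask charged with 0.12 M of X had 2.08 equiv of D. There f × c(D) / c(X) comes to 208%, above the ceiling, so the rule gives 100%. That neighbour reached L 100% at 8.00 min, with 0% of its X left.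

The readings were computed with made-up constants, noise included.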